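**Plan**

- Retrosynthesis: cut the three O–S bonds (back to kaempferol) and the two benzyl ethers, then O1–C2 (ring C) and C4a–C8a (ring A). This unrolls the flavone into one linear C15 chain stored as a 4-hydroxy-2-pyranone, which is cut at C2–C3 and C4–C4a.
- Enabling feature: the oxygens on C5, C7 and C8a of ring A sit on every second carbon, as in an acetate-derived chain, and C4–C3–C2 of ring C are simply the next three carbons of that chain.
- Forward: two polyanion acylations join the chain (C4–C4a, then C2–C3). One operation then opens the pyranone, closes ring A by Claisen condensation and closes ring C by cyclodehydration.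
- End game: hydrogenolysis of both benzyl ethers, sulfation of O3, O7 and O4' with the hydrogen-bonded 5-OH left free, and cation exchange to the acid form.
- Stereochemistry: the target has no stereocentre; the one labile centre of the chain (the future C3) becomes trigonal when ring C forms.

Key step: step 3

Remark: compounds 5, 6 and 7 hold one configurationally labile carbon between two carbonyl groups; they are racemic, one enantiomer is drawn, and the centre disappears in step 3. The target is taken as the free tris(hydrogen sulfate) as drawn, with salt 10 as its storable form.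

Step 1
Reactants: 1 4-hydroxy-6-methyl-2H-pyran-2-one (triacetic acid lactone); 2 methyl 2-(benzyloxy)acetate
Product: 3 6-[3-(benzyloxy)-2-oxopropyl]-4-hydroxy-2H-pyran-2-one
Conditions: 1 (2.1 equiv), LiN(iPr)2 (4.2 equiv, commercial solution), THF, −78 to 0 °C; then 2 (1.0 equiv), −78 °C to rt; aq. HCl
Reagents that add atoms: none
Why: Claisen-type acylation of a pyranone dianion: two equivalents of LiN(iPr)2 remove the hydroxyl proton and one methyl proton of 1, the exocyclic carbanion of this vinylogous acetoacetate dianion is its most nucleophilic site and attacks the ester carbonyl of 2, and the second equivalent of dianion takes up the newly acidic methylene proton of the product so that the acylation runs to completion.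

Step 2
Reactants: 3 6-[3-(benzyloxy)-2-oxopropyl]-4-hydroxy-2H-pyran-2-one; 4 methyl 4-(benzyloxy)benzoate
Product: 5 6-[3-(benzyloxy)-4-[4-(benzyloxy)phenyl]-2,4-dioxobutyl]-4-hydroxy-2H-pyran-2-one
Conditions: LiN(iPr)2 (4.2 equiv, commercial solution), THF, −78 to 0 °C; then 4 (1.1 equiv), 0 °C to rt; aq. HCl
Reagents that add atoms: none
Why: Terminal acylation of a polyanion: three equivalents of base ionise the hydroxyl, the doubly activated inner methylene and last the benzyloxy-bearing terminal carbon of 3, this last-formed and most basic carbanion attacks the non-enolisable benzoate 4 (Claisen condensation), and the fourth equivalent keeps the more acidic diketone product as its salt until the acid quench.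

Step 3
Reactants: 5 6-[3-(benzyloxy)-4-[4-(benzyloxy)phenyl]-2,4-dioxobutyl]-4-hydroxy-2H-pyran-2-one
Product: 8 3-(benzyloxy)-2-[4-(benzyloxy)phenyl]-5,7-dihydroxy-4H-chromen-4-one, via open-chain tetraketo methyl ester 6 (not isolated), via trihydroxyphenyl diketone 7 (not isolated)
Conditions: Mg(OMe)2 (8 equiv, commercial solution), dry MeOH, reflux, argon; then HCl (2 M, MeOH–H2O, pH 1), 50 °C
Reagents that add atoms: none
Why: Methoxide opens the lactone of 5 at its carbonyl carbon to the magnesium-chelated tetraketo ester 6, in which the methylene between the two central ketones (the future C4a) adds to the ester carbon (the future C8a), expels methoxide and enolises to the aromatic ring A of 7. The closest known reaction type is the Mg(OMe)2-induced Claisen recyclisation of 6-(2-oxoalkyl)-4-hydroxy-2-pyranones and 3,5,7-triketo esters to acylphloroglucinols, followed by the acid cyclodehydration of an ortho-hydroxyaryl 1,3-diketone to a chromone, as in the Baker–Venkataraman flavone synthesis. Ring A closes in a 6-exo-trig (enolexo) Claisen mode, and ring C closes by 6-exo-trig addition of a phenolic oxygen to the aryl ketone carbon (the future C2), followed by loss of water from the hemiketal. No stereocentre is created, and the labile benzyloxy-bearing carbon becomes the trigonal C3 of the flavone. The step needs the Claisen mode to win over the aldol mode (ester-side methylene onto the ketone that is to become C4) and over relactonisation; the dry magnesium methoxide medium holds the terminal keto ester as a chelated enolate that is a poor aldol donor, while the attacking carbon is activated by two ketones and the ester sits in the same chelate. Because ring A of 7 is symmetric about its acyl group, either ortho hydroxyl gives the same chromone, and the 5,7-diol emerges unprotected.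

Step 4
Reactants: 8 3-(benzyloxy)-2-[4-(benzyloxy)phenyl]-5,7-dihydroxy-4H-chromen-4-one
Product: 9 kaempferol, 3,5,7-trihydroxy-2-(4-hydroxyphenyl)-4H-chromen-4-one
Conditions: H2 (1 atm), 10% Pd on carbon, EtOAc–MeOH (1:1), rt
Reagents that add atoms: none
Why: Catalytic hydrogenolysis of benzyl ethers: both benzylic C–O bonds are cleaved on palladium at room temperature and one atmosphere, conditions under which the chromone carbonyl and the C2=C3 bond of the vinylogous ester are not reduced.

Step 5
Reactants: 9 kaempferol
Product: 10 tris(triethylammonium) kaempferol 3,7,4'-trisulfate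
Conditions: SO3·NEt3 (12 equiv), N,N-dimethylacetamide, 65 °C, HPLC control; reversed-phase C18 chromatography
Reagents that add atoms: sulfur trioxide–triethylamine complex, CC[N+](CC)(CC)S(=O)(=O)[O-]
Why: O-Sulfation with an amine–sulfur trioxide complex: the 7-, 4'- and 3-hydroxyls are sulfated (in that order of ease), whereas the 5-hydroxyl, tied to the C4 carbonyl by a strong hydrogen bond, is the least acidic and least nucleophilic oxygen and should stay free when the reaction is stopped at the trisulfate.

Step 6
Reactants: 10 tris(triethylammonium) kaempferol 3,7,4'-trisulfate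
Product: 11 kaempferol 3,7,4'-tri-O-sulfate, 5-hydroxy-4-oxo-2-[4-(sulfooxy)phenyl]-4H-chromene-3,7-diyl bis(hydrogen sulfate)
Conditions: Dowex 50W sulfonic acid resin (hydrogen form), H2O, 0–5 °C; freeze-drying at once
Reagents that add atoms: none
Why: Cation exchange on a sulfonic acid resin: triethylammonium is retained and replaced by protons, and the aryl and enol hydrogen sulfates, being strong acids, should pass through unchanged if the eluate is kept cold and freeze-dried at once.

**Compound list**

1 | 4-hydroxy-6-methyl-2H-pyran-2-one | Cc1cc(O)cc(=O)o1 | starting material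
2 | methyl 2-(benzyloxy)acetate | COC(=O)COCc1ccccc1 | starting material
3 | 6-[3-(benzyloxy)-2-oxopropyl]-4-hydroxy-2H-pyran-2-one | O=c1cc(O)cc(CC(=O)COCc2ccccc2)o1 | intermediate
4 | methyl 4-(benzyloxy)benzoate | COC(=O)c1ccc(OCc2ccccc2)cc1 | starting material
5 | 6-[3-(benzyloxy)-4-[4-(benzyloxy)phenyl]-2,4-dioxobutyl]-4-hydroxy-2H-pyran-2-one (racemic, labile centre, one enantiomer drawn) | O=c1cc(O)cc(CC(=O)[C@@H](OCc2ccccc2)C(=O)c2ccc(OCc3ccccc3)cc2)o1 | intermediate
6 | methyl 8-(benzyloxy)-9-[4-(benzyloxy)phenyl]-3,5,7,9-tetraoxononanoate (racemic, one enantiomer drawn; formed in the flask, not isolated) | COC(=O)CC(=O)CC(=O)CC(=O)[C@@H](OCc1ccccc1)C(=O)c1ccc(OCc2ccccc2)cc1 | intermediate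
7 | 2-(benzyloxy)-1-[4-(benzyloxy)phenyl]-3-(2,4,6-trihydroxyphenyl)propane-1,3-dione (racemic, one enantiomer drawn; formed in the flask, not isolated) | O=C(c1c(O)cc(O)cc1O)[C@@H](OCc1ccccc1)C(=O)c1ccc(OCc2ccccc2)cc1 | intermediate
8 | 3-(benzyloxy)-2-[4-(benzyloxy)phenyl]-5,7-dihydroxy-4H-chromen-4-one | O=c1c(OCc2ccccc2)c(-c2ccc(OCc3ccccc3)cc2)oc2cc(O)cc(O)c12 | intermediate
9 | kaempferol, 3,5,7-trihydroxy-2-(4-hydroxyphenyl)-4H-chromen-4-one | O=c1c(O)c(-c2ccc(O)cc2)oc2cc(O)cc(O)c12 | intermediate
10 | tris(triethylammonium) kaempferol 3,7,4'-trisulfate | O=c1c(OS(=O)(=O)[O-])c(-c2ccc(OS(=O)(=O)[O-])cc2)oc2cc(OS(=O)(=O)[O-])cc(O)c12.CC[NH+](CC)CC.CC[NH+](CC)CC.CC[NH+](CC)CC | intermediate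
11 | kaempferol 3,7,4'-tri-O-sulfate | O=c1c(OS(=O)(=O)O)c(-c2ccc(OS(=O)(=O)O)cc2)oc2cc(OS(=O)(=O)O)cc(O)c12 | target

**Step count and risks**

Total step count: 6. Longest linear sequence: 6 steps (1 to 11; 2 and 4 enter as purchased building blocks).

Steps most likely to fail:

1. Step 3. The opened chain may fold the wrong way (aldol closure from the ester-side methylene, or closure through the hindered benzyloxy-bearing carbon), may simply relactonise, or its aryl diketone end may be cut by methoxide in a retro-Claisen cleavage before ring A closes. Fallback, setting out from 3 and coming back at 8: the Claisen fold is carried out one stage earlier, on the shorter pyranone 3, where Mg(OMe)2 in methanol gives the documented acylphloroglucinol outcome and forms the same C4a–C8a bond. This should deliver 2-(benzyloxy)-1-(2,4,6-trihydroxyphenyl)ethan-1-one F1. Ring C is then built by an Allan–Robinson condensation of F1 with 4-(benzyloxy)benzoic anhydride and potassium 4-(benzyloxy)benzoate (neat, about 175 °C), which should give the O-aroylated flavone 3-(benzyloxy)-2-[4-(benzyloxy)phenyl]-4-oxo-4H-chromene-5,7-diyl bis[4-(benzyloxy)benzoate] F2. KOH in aqueous ethanol at reflux then cleaves the two aryl esters and returns the route to 8.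

2. Step 2. The third deprotonation may stay incomplete, or the hindered, oxygen-bearing carbanion may be acylated too slowly by the electron-rich benzoate, so that proton transfer, acylation on the pyranone oxygen or rearrangement of the benzyloxy carbanion takes over. Fallback, setting out from 3 and coming back at 5: the same trianion is trapped at −78 °C with the far more electrophilic 4-(benzyloxy)benzaldehyde (aldol addition) to give 6-[3-(benzyloxy)-4-[4-(benzyloxy)phenyl]-4-hydroxy-2-oxobutyl]-4-hydroxy-2H-pyran-2-one F3 as a mixture of diastereomers. Oxidation of its benzylic alcohol with 2-iodoxybenzoic acid (EtOAc, reflux), a reagent suited to turning β-hydroxy ketones into β-diketones, then gives 5 and erases the carbinol stereocentre of F3.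

3. Step 5. Sulfation may stop short at the hindered, hydrogen-bonded O3 or run on to O5, and the resulting anionic mixtures are hard to separate. Fallback, setting out from 9 and coming back at 11: 9 is treated with three equivalents of 2,2,2-trichloroethyl chlorosulfate (Et3N, 4-dimethylaminopyridine, THF, 0 °C) to give the neutral protected sulfate kaempferol 3,7,4'-tris(2,2,2-trichloroethyl sulfate) F4, which can be freed from regioisomers on silica gel. Reductive removal of the trichloroethyl groups (Zn dust, HCO2NH4, MeOH, rt) gives triammonium kaempferol 3,7,4'-trisulfate F5, and the cation exchange of step 6 applied to F5 gives 11.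

**Further compounds**

F1 | step 3 | 2-(benzyloxy)-1-(2,4,6-trihydroxyphenyl)ethan-1-one | O=C(COCc1ccccc1)c1c(O)cc(O)cc1O
F2 | step 3 | 3-(benzyloxy)-2-[4-(benzyloxy)phenyl]-4-oxo-4H-chromene-5,7-diyl bis[4-(benzyloxy)benzoate] | O=C(Oc1cc(OC(=O)c2ccc(OCc3ccccc3)cc2)c2c(=O)c(OCc3ccccc3)c(-c3ccc(OCc4ccccc4)cc3)oc2c1)c1ccc(OCc2ccccc2)cc1
F3 | step 2 | 6-[3-(benzyloxy)-4-[4-(benzyloxy)phenyl]-4-hydroxy-2-oxobutyl]-4-hydroxy-2H-pyran-2-one (mixture of racemic diastereomers) | O=c1cc(O)cc(CC(=O)C(OCc2ccccc2)C(O)c2ccc(OCc3ccccc3)cc2)o1
F4 | step 5 | kaempferol 3,7,4'-tris(2,2,2-trichloroethyl sulfate) | O=c1c(OS(=O)(=O)OCC(Cl)(Cl)Cl)c(-c2ccc(OS(=O)(=O)OCC(Cl)(Cl)Cl)cc2)oc2cc(OS(=O)(=O)OCC(Cl)(Cl)Cl)cc(O)c12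
F5 | step 5 | triammonium kaempferol 3,7,4'-trisulfate | O=c1c(OS(=O)(=O)[O-])c(-c2ccc(OS(=O)(=O)[O-])cc2)oc2cc(OS(=O)(=O)[O-])cc(O)c12.[NH4+].[NH4+].[NH4+]
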